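Late readings tell you most. At 50.0 min the birch run holds 50.1% right-handed substrate but 24.6% left-handed, each charged as 0.5 of the pair.

common to all: left-handed substrate 20 mM; right-handed substrate 20 mM
- alder: partner 0.60 equiv (fed, over 15 min); precatalyst 2 mol%; run made earlier; the fed solution adds 0.20 times the starting volume
- birch: partner 2.4 equiv (fed, over 15 min); precatalyst 2 mol%; run made earlier; the fed solution adds 0.20 times the starting volume
- larch: partner 1.2 equiv (fed, over 15 min); precatalyst 1 mol%; run made earlier; the fed solution adds 0.20 times the starting volume
- flask: partner 1.20 equiv (fed, over 15 min); precatalyst 2 mol%; the fed solution adds 0.20 times the starting volume; time 1.0 h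

| run | time / min | left-handed substrate / % | right-handed substrate / % |
|---|---|---|---|
| alder | 6.00 | 50.7 | 50.1 |
| alder | 15.0 | 49.7 | 50.4 |
| alder | 20.0 | 48.6 | 50.3 |
| alder | 30.0 | 45.5 | 50.1 |
| alder | 40.0 | 43.2 | 49.6 |
| alder | 50.0 | 42.4 | 48.9 |
| birch | 4.00 | 50.1 | 50.1 |
| birch | 6.00 | 49.6 | 50.2 |
| birch | 8.00 | 49.1 | 50.8 |
| birch | 15.0 | 46.4 | 50.4 |
| birch | 20.0 | 42.9 | 50.4 |
| birch | 30.0 | 36.1 | 49.3 |
| birch | 50.0 | 24.6 | 50.1 |
| larch | 4.00 | 49.9 | 50.5 |
| larch | 8.00 | 49.4 | 50.7 |
| larch | 15.0 | 48.1 | 49.0 |
| larch | 25.0 | 46.9 | 50.5 |
| larch | 50.0 | 41.5 | 50.8 |

(each reading ± 0.5 percentage points)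

- catalyst is single-handed; left-handed substrate and right-handed substrate are mirror images of each other, charged as a racemate, each of them at the stated concentration
- charges are per starting volume, the dose included; the dosed solution carries all of it
- the numbers in the tables scatter by 0.5 percentage points (one standard deviation)
- an excess is below zero if the other one leads

* part of the left-handed substrate and right-handed substrate charged together that has reacted at 1.0 h
* excess of left-handed product over right-handed product in the product at 1.0 h
* excess of right-handed substrate over left-handed substrate among what is left of the two at 1.0 h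

Follow one left-handed molecule. At each moment it reacts or waits, so the fraction f of its charge still there is its chance of surviving. Take −ln f as its exposure. In birch at 50.0 min that is 0.709. Suppose the chance per moment goes with partner times catalyst (pseudo-first-order in the substrate). Then exposure goes with equivalents times loading, and the flask has 0.500 of birch's product.

But does that scaling hold? Alder and larch reach the same product by different routes, so both should read 0.177. At 50.0 min they read 0.165 and 0.186. I keep it.

But birch stops at 50.0 min, and you are asked about 1.0 h. Birch's last stretch adds exposure at 0.0192 min⁻¹, so I extend it at that slope.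

And the slow start? The birch feed also lasts 15 min, so I take the same start, scaled like the rest.

My figure for the flask is 0.451: the exposure, minus the logarithm of the chance that a left-handed molecule survives to 1.0 h. With the right-handed substrate held at its charge, I get c = 18.2% and eS = 22.2%. This reckoning holds no right-handed loss, so it gives no eP.

The forecast says c 18.2% (15.5% to 21%), eP 98% (93% to 100%), eS 21.8% (18.5% to 25.5%). Its exponent is 0.45, and it says alder and larch “should then match, and they do”. Its eS stands below mine.

    precatalyst ⇌ catalyst (K = 11.0, k = 4.80 × 10⁻⁴ s⁻¹)
    partner + catalyst + left-handed substrate → catalyst + left-handed product (k = 56.0 L² mol⁻² s⁻¹)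
    partner + catalyst + right-handed substrate → catalyst + right-handed product (k = 0.420 L² mol⁻² s⁻¹)
    catalyst ⇌ dormant form (K = 0.870, k = 2.20 × 10⁻⁴ s⁻¹)

The flask gives c 17.9%, eP 98.2%, eS 21.5%, with an exposure of 0.439. At 0.558 h the left-handed substrate's half-life by its step is 1.2 h, far shorter than the right-handed substrate's 170 h.

Take a neighbour flask, the same recipe with 0.480 equiv of partner. Its exposure should be 0.180, a survival chance of 83.5%. The neighbour flask keeps 84% of its left-handed substrate and reaches c 8.00%.

The runs are simulated from invented constants; noise was put on by code.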